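The ratio to read this flask by is the equivalents of reagent per starting material in the charge, E = 1.50. You want to know how high target climbs here and when, and E is the coordinate along which the earlier runs line up.

| flask | starting material | reagent | remark | time |
|---|---|---|---|---|
| zeta | 13 mM | 30 mM | run made earlier |  |
| alpha | 30 mM | 30 mM | run made earlier |  |
| gamma | 20 mM | 15 mM | run made earlier |  |
| flask | 20 mM | 30.0 mM |  | 5.0 h |

| run | time / h | target / % |
|---|---|---|
| zeta | 0.0417 | 23.7 |
| zeta | 0.100 | 19.9 |
| zeta | 0.250 | 7.7 |
| zeta | 0.667 | 0.1 |
| zeta | 1.50 | 0 |
| zeta | 4.00 | 0.3 |
| alpha | 0.0417 | 25.1 |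
| alpha | 0.100 | 26.1 |
| alpha | 0.250 | 17.5 |
| alpha | 0.667 | 8.5 |
| alpha | 1.50 | 4.2 |
| alpha | 4.00 | 1.5 |
| gamma | 0.0417 | 24.9 |
| gamma | 0.133 | 29.9 |
| gamma | 0.417 | 24.9 |
| gamma | 1.33 | 19.2 |
| gamma | 4.00 | 18.7 |

(readings scatter by 0.5 percentage points)

- the best time, 5.0 h at the latest, for target
- the amount of target, in percent of the starting material charged, at that time
- earliest time at which at least nineteen twentieths of that best amount are there, in min
- latest time at which they still are

- a reading or a percentage of target counts all its forms, free or not

The highest target reading falls as E rises: 29.9% in gamma at E = 0.750, 26.1% in alpha at 1.00 and 23.7% in zeta at 2.31. The tails part the same way, for at 0.667 h zeta reads 0.1% against alpha's 8.5%. Your flask has a higher E than alpha and a lower one than zeta, so I take alpha's peak reading as the bound from above and zeta's as the bound from below, and I put the peak between zeta's 0.0417 h and alpha's 0.100 h. Both ends are soft, since each is a reading with scatter 0.5 percentage points that may stand beside the peak rather than on it. To tighten the bracket, join the ends by a straight line in E, which gives me 25.2% at 0.0777 h, and by hand I go no further.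

The forecast put 26.5% at 0.065 h, with the window from 2.8 min to 0.09 h, and called these “envelope estimates”; its best stands above my upper bound. The flask gives 24.6% at 0.0513 h, with the window from 1.83 min to 0.0824 h, so amount and time both fall inside my bracket, the amount 0.60 points under my join and the time earlier than it.

    starting material + reagent ⇌ intermediate (K = 100 /M, k = 3.30 /M/s)
    intermediate ⇌ target + by-product (K = 0.00110 M, k = 0.0100 /s)
    reagent + target → over-reaction product (k = 0.160 /M/s)
    starting material + by-product → side product (k = 5.50 /M/s)
    starting material + target ⇌ idle adduct, settled at all times (K = 110 /M)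

The order in E goes on past the bracket: from 24.6% in this flask at E = 1.50, a neighbour charged with 120 mM of reagent, at 6.00 equiv, reaches 15.3%, less than zeta's highest reading. In this flask at 0.159 h the half-life of free target by its turning with reagent into over-reaction product is 0.082 h, short against the 5.0 h allowed. At 5.00 h this flask holds 0% target, 50.6% over-reaction product and 49.4% side product, with starting material, its limiting reagent, at 0%.

Readings and results come from a simulation on assumed constants.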